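**Plan**
Retrosynthesis: O7–H from its methoxymethyl (MOM) acetal; the ketone from a C6 formyl group plus 4-methoxybenzylmagnesium chloride (cut C(=O)–CH2); C5–OMe from C5–F; C6–CHO from C6–H; C3=C4 from a C4 carbinol.
The pyran ring is then cut at C3–C4 and O1–C8a together, giving 2,6-difluoro-4-(methoxymethoxy)benzaldehyde and the three-atom unit C3H2–C2(CH3)2–O1 as a carbon,oxygen-dianion.
Forward: the benzene ring is bought complete; the pyran ring is fused onto it in step 2 (as the chroman-4-ol) and unsaturated in step 3; the acyl chain is then built on C6 by formylation, Grignard addition and oxidation.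
Enabling feature: C4 sits on C4a, ortho to C8a which carries O1, and the benzene ring has heteroatoms on C5, C7 and C8a. A benzaldehyde with fluorine on both ortho carbons and oxygen para has a mirror plane through C4a and C7, so either C–F bond can become C8a–O1.
The fluorine left on C5 is a helper: with the C7 acetal oxygen it directs lithiation to C6, and it is exchanged for methoxide once the C6 formyl group stands ortho to it.
Stereochemistry: the target has no stereocentre (C3=C4 lies in a six-membered ring); the carbinol centres of 6 and 14 are racemic and are erased in steps 3 and 7.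

Key step: step 2

Remark: 1, 3 and 13 (the last as a THF solution) are taken as commercially available; all chiral intermediates are racemic.

Step 1
Reactants: 1 2,6-difluoro-4-hydroxybenzaldehyde
Product: 2 2,6-difluoro-4-(methoxymethoxy)benzaldehyde
Conditions: MOMCl, i-Pr2NEt, CH2Cl2, 0 °C to rt
Reagents that add atoms: chloromethyl methyl ether, COCCl
Why: Williamson-type O-alkylation of the acidic phenol with the reactive α-chloro ether gives the methoxymethyl acetal, which should withstand the organolithium, alkoxide and Grignard reagents that follow and helps to direct the lithiation of step 4.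

Step 2
Reactants: 2 2,6-difluoro-4-(methoxymethoxy)benzaldehyde; 3 1-chloro-2-methylpropan-2-ol
Product: 6 5-fluoro-7-(methoxymethoxy)-2,2-dimethyl-3,4-dihydro-2H-chromen-4-ol (racemic), via lithium 1-lithio-2-methylpropan-2-olate 4 (not isolated), via dilithium 1-aryl-3-methylbutane-1,3-diolate 5 (not isolated)
Conditions: 3, n-BuLi, THF, −78 °C; lithium naphthalenide (LiC10H8, 2 equiv), −78 °C; add 2, −78 °C; then KOt-Bu, DMPU, 90 °C; H2O
Reagents that add atoms: none
Why: Two-electron reduction of the lithium alkoxide of 3 exchanges chloride for lithium and gives the β-oxido organolithium 4, whose carbanion carbon (future C3) adds to the formyl carbon of 2 (future C4) at −78 °C; potassium exchange and heat then let the tertiary alkoxide (future O1) displace fluoride from the ortho carbon (future C8a) by addition–elimination. The closest known reaction types are the 1,3-diol synthesis from β-oxido organolithium compounds and aldehydes and the intramolecular displacement of aryl fluoride by an alkoxide that is used to make chromans. The pyran ring closes in the 6-exo-trig mode at the aromatic carbon, while the secondary alkoxide on C4 would need a four-membered ring and stays out. The new stereocentre C4 forms as a racemate with no control element, which is accepted because step 3 removes it. The step needs carbon to react before oxygen, which the temperature secures (the C–Li end adds to the aldehyde at −78 °C, where the O–Li end is inert toward aryl fluoride), and it needs one fluorine of two, which the mirror plane of 2 makes a non-question; the cyclised ring carries one more donor and should resist a second displacement by tert-butoxide.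

Step 3
Reactants: 6 5-fluoro-7-(methoxymethoxy)-2,2-dimethyl-3,4-dihydro-2H-chromen-4-ol
Product: 8 5-fluoro-7-(methoxymethoxy)-2,2-dimethyl-2H-chromene, via chroman-4-yl methanesulfonate 7 (not isolated)
Conditions: MsCl, Et3N, CH2Cl2, 0 °C to 40 °C
Reagents that add atoms: none
Why: Mesylation of the benzylic C4 hydroxyl and amine-induced elimination (the C4 position is activated by O1 and the C7 oxygen, and C3 holds the only β-hydrogens) should give the C3=C4 bond, the standard dehydration of a chroman-4-ol to a 2H-chromene under conditions that spare the acetal, and erases the C4 stereocentre.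

Step 4
Reactants: 8 5-fluoro-7-(methoxymethoxy)-2,2-dimethyl-2H-chromene
Product: 11 5-fluoro-7-(methoxymethoxy)-2,2-dimethyl-2H-chromene-6-carbaldehyde, via 6-lithiochromene 9 (not isolated), via lithium hemiaminalate 10 (not isolated)
Conditions: n-BuLi, THF, −78 °C; DMF, −78 °C to 0 °C; H2O
Reagents that add atoms: N,N-dimethylformamide, CN(C)C=O
Why: Directed ortho-metalation: the C6 hydrogen lies between fluorine, the strongest acidifying ortho substituent, and the chelating acetal oxygen, whereas C8 has no fluorine neighbour, so n-BuLi should remove it selectively at −78 °C (cold enough to keep the ortho-fluoro aryllithium from losing LiF), and DMF formylates the aryllithium.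

Step 5
Reactants: 11 5-fluoro-7-(methoxymethoxy)-2,2-dimethyl-2H-chromene-6-carbaldehyde
Product: 12 5-methoxy-7-(methoxymethoxy)-2,2-dimethyl-2H-chromene-6-carbaldehyde
Conditions: NaOMe, MeOH–DMSO, 70 °C
Reagents that add atoms: sodium methoxide, C[O-].[Na+]
Why: Nucleophilic aromatic substitution by addition–elimination: the fluorine on C5 now stands ortho to the C6 formyl group, which stabilises the anionic adduct, while the oxygen substituents on C7 and C8a are meta to the carbon attacked.

Step 6
Reactants: 12 5-methoxy-7-(methoxymethoxy)-2,2-dimethyl-2H-chromene-6-carbaldehyde; 13 4-methoxybenzylmagnesium chloride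
Product: 14 1-[5-methoxy-7-(methoxymethoxy)-2,2-dimethyl-2H-chromen-6-yl]-2-(4-methoxyphenyl)ethan-1-ol (racemic)
Conditions: THF, 0 °C to rt; H2O
Reagents that add atoms: none
Why: Grignard 1,2-addition of the benzylic organomagnesium reagent to the non-enolisable aldehyde, helped by chelation to the flanking ether oxygens, should give the secondary alcohol as a racemate, which is acceptable because the centre is oxidised away in step 7.

Step 7
Reactants: 14 1-[5-methoxy-7-(methoxymethoxy)-2,2-dimethyl-2H-chromen-6-yl]-2-(4-methoxyphenyl)ethan-1-ol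
Product: 15 1-[5-methoxy-7-(methoxymethoxy)-2,2-dimethyl-2H-chromen-6-yl]-2-(4-methoxyphenyl)ethan-1-one
Conditions: Dess–Martin periodinane, CH2Cl2, rt
Reagents that add atoms: none
Why: Dess–Martin oxidation of the secondary alcohol to the aryl benzyl ketone runs at room temperature under near-neutral conditions that should leave the acetal, the electron-rich rings and the chromene double bond alone.

Step 8
Reactants: 15 1-[5-methoxy-7-(methoxymethoxy)-2,2-dimethyl-2H-chromen-6-yl]-2-(4-methoxyphenyl)ethan-1-one
Product: 16 1-(7-hydroxy-5-methoxy-2,2-dimethyl-2H-chromen-6-yl)-2-(4-methoxyphenyl)ethan-1-one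
Conditions: HCl (cat.), MeOH, 40 °C
Reagents that add atoms: none
Why: Acid-catalysed acetal exchange with methanol removes the methoxymethyl group, helped by the neighbouring carbonyl group, under conditions mild enough for the 2,2-dimethyl-2H-chromene, and the freed C7 hydroxyl is held by a hydrogen bond to the ketone.

**Compound list**
1 | 2,6-difluoro-4-hydroxybenzaldehyde | O=Cc1c(F)cc(O)cc1F | starting material
2 | 2,6-difluoro-4-(methoxymethoxy)benzaldehyde | COCOc1cc(F)c(C=O)c(F)c1 | intermediate
3 | 1-chloro-2-methylpropan-2-ol | CC(C)(O)CCl | starting material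
4 | lithium 1-lithio-2-methylpropan-2-olate | [Li]CC(C)(C)O[Li] | intermediate (not isolated)
5 | dilithium 1-[2,6-difluoro-4-(methoxymethoxy)phenyl]-3-methylbutane-1,3-diolate (racemic) | [Li]OC(CC(C)(C)O[Li])c1c(F)cc(OCOC)cc1F | intermediate (not isolated)
6 | 5-fluoro-7-(methoxymethoxy)-2,2-dimethyl-3,4-dihydro-2H-chromen-4-ol (racemic) | COCOc1cc(F)c2C(O)CC(C)(C)Oc2c1 | intermediate
7 | 5-fluoro-7-(methoxymethoxy)-2,2-dimethyl-3,4-dihydro-2H-chromen-4-yl methanesulfonate (racemic) | COCOc1cc(F)c2C(OS(C)(=O)=O)CC(C)(C)Oc2c1 | intermediate (not isolated)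
8 | 5-fluoro-7-(methoxymethoxy)-2,2-dimethyl-2H-chromene | COCOc1cc(F)c2C=CC(C)(C)Oc2c1 | intermediate
9 | [5-fluoro-7-(methoxymethoxy)-2,2-dimethyl-2H-chromen-6-yl]lithium | COCOc1cc2OC(C)(C)C=Cc2c(F)c1[Li] | intermediate (not isolated)
10 | lithium (dimethylamino)[5-fluoro-7-(methoxymethoxy)-2,2-dimethyl-2H-chromen-6-yl]methanolate | COCOc1cc2OC(C)(C)C=Cc2c(F)c1C(O[Li])N(C)C | intermediate (not isolated)
11 | 5-fluoro-7-(methoxymethoxy)-2,2-dimethyl-2H-chromene-6-carbaldehyde | COCOc1cc2OC(C)(C)C=Cc2c(F)c1C=O | intermediate
12 | 5-methoxy-7-(methoxymethoxy)-2,2-dimethyl-2H-chromene-6-carbaldehyde | COCOc1cc2OC(C)(C)C=Cc2c(OC)c1C=O | intermediate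
13 | 4-methoxybenzylmagnesium chloride | COc1ccc(C[Mg]Cl)cc1 | starting material
14 | 1-[5-methoxy-7-(methoxymethoxy)-2,2-dimethyl-2H-chromen-6-yl]-2-(4-methoxyphenyl)ethan-1-ol (racemic) | COCOc1cc2OC(C)(C)C=Cc2c(OC)c1C(O)Cc1ccc(OC)cc1 | intermediate
15 | 1-[5-methoxy-7-(methoxymethoxy)-2,2-dimethyl-2H-chromen-6-yl]-2-(4-methoxyphenyl)ethan-1-one | COCOc1cc2OC(C)(C)C=Cc2c(OC)c1C(=O)Cc1ccc(OC)cc1 | intermediate
16 | 1-(7-hydroxy-5-methoxy-2,2-dimethyl-2H-chromen-6-yl)-2-(4-methoxyphenyl)ethan-1-one | COc1ccc(CC(=O)c2c(O)cc3OC(C)(C)C=Cc3c2OC)cc1 | target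

Total step count: 8. Longest linear sequence: 8 steps (from 1).

**Steps most likely to fail**

Step 2. What may go wrong: the β-oxido organolithium loses lithium oxide to give 2-methylpropene before it meets the aldehyde, or the fluoride displacement stalls because the ring has lost its formyl activation once the addition has taken place. Fallback (sets out from 2, returns at 8): the order of the two bond formations is reversed and the carbon–carbon bond is made by metathesis. While the formyl group still activates the ring, one fluorine of 2 is displaced by the sodium alkoxide of 2-methylbut-3-en-2-ol (NaH, THF, 0 °C to rt) to give 2-fluoro-4-(methoxymethoxy)-6-[(2-methylbut-3-en-2-yl)oxy]benzaldehyde F1. Wittig methylenation (Ph3P=CH2, THF, 0 °C) gives 1-ethenyl-2-fluoro-4-(methoxymethoxy)-6-[(2-methylbut-3-en-2-yl)oxy]benzene F2. Ring-closing olefin metathesis (second-generation Grubbs catalyst, CH2Cl2, 40 °C) should then give 8 directly, so that steps 2 and 3 are both replaced.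

Step 4. What may go wrong: competing deprotonation at C8, or loss of lithium fluoride from the ortho-fluoro aryllithium to an aryne if the temperature rises before the formamide has reacted. Fallback (sets out from 8, returns at 11): electrophilic instead of anionic formylation. The acetal is removed (HCl cat., MeOH) to give 5-fluoro-2,2-dimethyl-2H-chromen-7-ol F3. Ortho-formylation of its magnesium phenoxide (MgCl2, Et3N, paraformaldehyde, MeCN, reflux) should go to C6, which is para to O1 and not wedged between two oxygen substituents as C8 is, to give 5-fluoro-7-hydroxy-2,2-dimethyl-2H-chromene-6-carbaldehyde F4. Renewed acetal formation (MOMCl, i-Pr2NEt) gives 11.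

Step 5. What may go wrong: slow displacement, because the formyl group is pushed by the donors on C7 and C8a and partly tied up as its methoxide adduct, so it activates C5 only weakly; forcing conditions then invite hydride-transfer disproportionation of the aldehyde. Fallback (sets out from 11, returns at 15): the carbonyl carbon is carried as a nitrile, a slimmer and stronger activator. 11 is converted through (E)-5-fluoro-7-(methoxymethoxy)-2,2-dimethyl-2H-chromene-6-carbaldehyde oxime F5 (NH2OH·HCl, NaOAc, EtOH; then Ac2O, 100 °C) into 5-fluoro-7-(methoxymethoxy)-2,2-dimethyl-2H-chromene-6-carbonitrile F6. NaOMe (MeOH–DMSO) gives 5-methoxy-7-(methoxymethoxy)-2,2-dimethyl-2H-chromene-6-carbonitrile F7. Addition of 13 (THF–toluene, 60 °C) gives, after work-up, 1-[5-methoxy-7-(methoxymethoxy)-2,2-dimethyl-2H-chromen-6-yl]-2-(4-methoxyphenyl)ethan-1-imine F8, and dilute aqueous acetic acid hydrolyses it to 15, which replaces steps 5 to 7.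

**Further compounds**
F1 | step 2 | 2-fluoro-4-(methoxymethoxy)-6-[(2-methylbut-3-en-2-yl)oxy]benzaldehyde | COCOc1cc(F)c(C=O)c(OC(C)(C)C=C)c1
F2 | step 2 | 1-ethenyl-2-fluoro-4-(methoxymethoxy)-6-[(2-methylbut-3-en-2-yl)oxy]benzene | COCOc1cc(F)c(C=C)c(OC(C)(C)C=C)c1
F3 | step 4 | 5-fluoro-2,2-dimethyl-2H-chromen-7-ol | Oc1cc(F)c2C=CC(C)(C)Oc2c1
F4 | step 4 | 5-fluoro-7-hydroxy-2,2-dimethyl-2H-chromene-6-carbaldehyde | Oc1cc2OC(C)(C)C=Cc2c(F)c1C=O
F5 | step 5 | (E)-5-fluoro-7-(methoxymethoxy)-2,2-dimethyl-2H-chromene-6-carbaldehyde oxime | COCOc1cc2OC(C)(C)C=Cc2c(F)c1/C=N/O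
F6 | step 5 | 5-fluoro-7-(methoxymethoxy)-2,2-dimethyl-2H-chromene-6-carbonitrile | COCOc1cc2OC(C)(C)C=Cc2c(F)c1C#N
F7 | step 5 | 5-methoxy-7-(methoxymethoxy)-2,2-dimethyl-2H-chromene-6-carbonitrile | COCOc1cc2OC(C)(C)C=Cc2c(OC)c1C#N
F8 | step 5 | 1-[5-methoxy-7-(methoxymethoxy)-2,2-dimethyl-2H-chromen-6-yl]-2-(4-methoxyphenyl)ethan-1-imine | COCOc1cc2OC(C)(C)C=Cc2c(OC)c1C(=N)Cc1ccc(OC)cc1
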